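## The problem

Compound 10 is the head-to-tail cyclobutane dimer of 2',4'-dihydroxychalcone: a four-membered ring with 2,4-dihydroxybenzoyl groups at C1 and C3 and phenyl groups at C2 and C4. All four ring carbons are stereocentres. The two aroyl groups are trans to each other and the two phenyl groups are trans to each other, so each aroyl group is cis to one neighbouring phenyl and trans to the other (the 1α,2α,3β,4β or α-truxillic arrangement). The molecule has a centre of symmetry and is achiral, so only relative configuration matters and every operation can be run twice on equivalent arms. This arrangement is not the all-trans one, so equilibration cannot be counted on to produce it, and no centre can be used to set another once the ring exists. The configuration therefore has to arrive with a cyclobutane whose four centres are already fixed, and α-truxillic acid 1 has exactly these. The groups that will not survive rough treatment are C1–H and C3–H, each α to a ketone on a strained ring: enolisation there leads to epimerisation or, because the second acyl group sits 1,3 to the first, to strain-driven retro-Michael opening; the electron-rich resorcinol rings should also be made last. The feature that permits the key step lies in the aryl rings: each 2,4-dihydroxybenzoyl ring (C1'–C6') is the didehydro form of a 4-acylcyclohexane-1,3-dione, in which C1'–C6' is a Michael bond and C3'–C4' a Claisen bond between an acylacetone (ketone carbon, C1', C2', C3') and an acrylate (C4', C5', C6'), with the oxygens at C2' and C4' already in place. The same 1,3-diketone, once deprotonated, masks the cyclobutyl ketone as a diketonate and shields C1–H and C3–H during the base steps.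

## Retrosynthesis

**10 ⇒ 9.** No skeletal bond is cut; two hydrogens are added back to each aryl ring, giving the bis(4-acylcyclohexane-1,3-dione) 9 (drawn as its enol). This moves the oxidisable phenols to the last step and turns each arene into a pattern of three carbonyl groups that condensation chemistry can assemble. The forward reaction needs an oxidant that acts on the enolised triketone and spares the product phenols and the cyclobutane methines.

**9 ⇒ 6 + 7 (through 8).** In each ring the bonds C1'–C6' and C3'–C4' are cut: four C–C bonds and two rings in one operation, leading to the open-chain bis(1,3-diketone) 6 and two molecules of methyl acrylate 7. The neighbouring cut at the ketone–C1' bond (acylating a preformed six-membered ring) would need a strongly basic ring enolate to meet an α-branched acyl donor, which invites ketene formation and epimerisation at C1/C3. The chosen cut instead uses the most acidic carbon of 6 as the first nucleophile, under catalytic base, and a commodity three-carbon ester as the partner. The forward reaction must add one acrylate per arm (adduct 8) and then close the ring from the terminal methyl group. Because the central C–H of 8 is ionised first, the closure has to run through the dienolate of the diketone, with more than two equivalents of base per arm. The second deprotonation must take the methyl group and never the cyclobutane methine.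

**6 ⇒ 4 (through 5) ⇒ 2 + 3.** A tert-butoxycarbonyl group is added back to the central carbon of each diketone arm (4), and the bond between the cyclobutyl carbonyl carbon and that carbon is then cut. This leads to the bis(acyl chloride) 2 and tert-butyl acetoacetate 3. Direct acylation of a simple methyl ketone enolate would be a step shorter, but the acetoacetate is a weakly basic, chelated nucleophile that reacts cleanly at carbon. The tert-butyl ester is chosen so that it leaves under acid (through the diketo acid 5) and no base ever meets the triacylmethane 4.

**2 ⇒ 1.** The acyl chloride 2 comes from α-truxillic acid 1 by functional-group change only. Compound 1 is purchased and carries all four stereocentres of 10 with both phenyl groups in place, so no bond to the cyclobutane ring is made or broken anywhere in the route.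

## Roads not taken

**Alternative 1:** The cut is at the two carbonyl–aryl bonds. The forward key step is a twofold Friedel–Crafts acylation: the cis,trans,cis dianhydride A1 is opened by two molecules of 1,3-dimethoxybenzene A2 under a Lewis acid, each anhydride acylating C4 of one arene, to give the diaroyl diacid A3.
- Merits: the template is a commodity, the aryl ketones arrive in one step with the phenols protected, and no arene has to be built or dehydrogenated. In these respects it is better than the chosen plan.
- Weak points: the two anhydrides have no inherent preference for opening in opposite senses, so the 1,3-placement of the aroyl groups in A3 is not secured. A3 also carries carboxyl groups where 10 has phenyl groups. Two decarboxylative arylations at secondary cyclobutane carbons would be needed; they pass through cyclobutyl radicals whose two faces differ only through the substituent across the ring, so the trans relation of the phenyl groups is left to chance. Four methyl ethers remain to be cleaved.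
- Comparison: the chosen plan sets against the shorter arene chemistry the fact that 1 already holds both phenyl groups in the correct relative configuration and that no stereocentre is created after its first step.

**Alternative 2:** The cut is at cyclobutane bonds C1–C2 and C3–C4, formed by [2+2] photocycloaddition of two molecules of coumarin A4 stacked antiparallel in a host lattice, giving the anti head-to-tail bis-lactone A5.
- Merits: each lactone ties a carbonyl carbon cis to its neighbouring aryl ring, and the anti head-to-tail arrangement gives exactly the 1α,2α,3β,4β pattern; A4 is cheap.
- Weak points: this is not the dimer that irradiation of A4 in solution favours, so the step depends on confinement in a lattice or cavity and is awkward to scale. After opening of A5 each aryl ring at C2 and C4 carries an ortho oxygen that 10 lacks, which costs two aryl C–O reductions. The carboxyl carbons must still be turned into 2,4-dihydroxyphenyl ketones, so the whole task of the chosen route remains.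
- Comparison: once the extra oxygens are removed, the material stands at the level of 1, which is bought. A5 would be the better entry only if 1 were unavailable or if analogues oxygenated on those rings were wanted; for 10 it is a longer way to the same cyclobutane.

**Alternative 3:** The cut is at the two cyclobutane–phenyl bonds. The trans bis(quinolin-8-yl amide) A6 would be arylated twice with iodobenzene A7 under divalent palladium catalysis with a silver carboxylate as iodide acceptor. Each chelating amide delivers phenyl to a methylene C–H on its own face, and the product sought is A8.
- Merits: the step is catalytic, the aryl group enters cis to the directing amide as the target requires locally, and two different aryl groups could be introduced for analogues. For unsymmetrical analogues it is better than the chosen plan.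
- Weak points: each amide is flanked by both methylene carbons, so one amide can place both phenyl groups on the same face, and over-arylation is possible; the 2,4-trans pattern rests on statistics and not on a controlling element. A8 is the bis-amide of 1, so two robust secondary amides would then have to be cleaved next to epimerisable methines, only to reach the diacid with which the chosen route begins.
- Comparison: the chosen plan starts where this road would arrive several steps later.

Key step: step 4

Assumption: 1 is purchased as the single centrosymmetric diastereomer. The stereodescriptors in all SMILES strings express relative configuration of achiral compounds, and the readily enolised side-chain methines of 4, 5, 8 and F3 are written without descriptors.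

## Route

Step 1
Reactants: 1 α-truxillic acid, (1α,2α,3β,4β)-2,4-diphenylcyclobutane-1,3-dicarboxylic acid
Product: 2 (1α,2α,3β,4β)-2,4-diphenylcyclobutane-1,3-dicarbonyl dichloride
Conditions: (COCl)2, DMF (cat.), CH2Cl2, 0 °C to rt
Reagents that add atoms: oxalyl chloride, ClC(=O)C(=O)Cl
Why: Acid chloride formation through the chloroiminium species from DMF; no base and no heating are involved, so the C1/C3 methines should keep their configuration, and the trans carboxyl groups cannot close to an anhydride.

Step 2
Reactants: 2 (1α,2α,3β,4β)-2,4-diphenylcyclobutane-1,3-dicarbonyl dichloride; 3 tert-butyl acetoacetate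
Product: 4 di-tert-butyl 2,2'-[(1α,2α,3β,4β)-2,4-diphenylcyclobutane-1,3-dicarbonyl]bis(3-oxobutanoate)
Conditions: 3 (2.4 equiv), MgCl2, pyridine, CH2Cl2, 0 °C to rt
Reagents that add atoms: none
Why: Magnesium-mediated C-acylation of a β-keto ester with an acyl chloride; the chelated magnesium enolate reacts at carbon, the triacylmethane product is held as its chelate against further acylation, and pyridine is a weak enough base that ketene formation from 2 should stay slow at 0 °C.

Step 3
Reactants: 4 di-tert-butyl 2,2'-[(1α,2α,3β,4β)-2,4-diphenylcyclobutane-1,3-dicarbonyl]bis(3-oxobutanoate)
Product: 6 1,1'-[(1α,2α,3β,4β)-2,4-diphenylcyclobutane-1,3-diyl]bis(butane-1,3-dione), via bis(diketo acid) 5 (not isolated)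
Conditions: CF3CO2H, CH2Cl2, rt
Reagents that add atoms: none
Why: Acidolysis of the tert-butyl esters (loss of 2-methylpropene) followed by spontaneous decarboxylation of the β,β'-diketo acid; under acid the triacylmethane cannot undergo retro-Claisen deacylation, and the ketone enolises into the diketone and not toward the cyclobutane.

Step 4
Reactants: 6 1,1'-[(1α,2α,3β,4β)-2,4-diphenylcyclobutane-1,3-diyl]bis(butane-1,3-dione); 7 methyl acrylate
Product: 9 [(1α,2α,3β,4β)-2,4-diphenylcyclobutane-1,3-diyl]bis[(2-hydroxy-4-oxocyclohex-1-en-1-yl)methanone], via bis(Michael adduct) 8 (not isolated)
Conditions: 7 (2.1 equiv), KOtBu (0.2 equiv), THF, 0 °C to rt; volatiles removed; KOtBu (6 equiv), THF, 0 °C to rt; then 1 M HCl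
Reagents that add atoms: none
Why: Catalytic tert-butoxide is quenched at once by the far more acidic diketone, so the only nucleophile present is the diketonate, which adds through its central carbon to 7 (Michael addition, bond C1'–C6' in each arm); the adduct is less acidic and more hindered than 6, which should hold the addition at one acrylate per arm, and it is carried on as 8 without isolation. With excess KOtBu each arm of 8 rests as its diketonate, and a second, reversible deprotonation at the terminal methyl group gives the dienolate whose CH2 terminus attacks the ester carbonyl with loss of methoxide (Claisen condensation, bond C3'–C4'). Each of the two rings closes in the same 6-(enolendo)-exo-trig mode. The closest known reactions are the Michael–Claisen annulation of methyl ketones with acrylates to cyclohexane-1,3-diones under KOtBu and the terminal acylation of 1,3-diketone dianions by esters to 1,3,5-triketones, here made intramolecular. No lasting stereocentre is created: the side-chain methines of 8 are enolisable, C1' ends as an enol carbon in 9, and C1–C4 are not touched. The selectivity needed is deprotonation at the methyl group and never at the cyclobutane methine: in the diketonate both are γ-positions, and the primary, unhindered methyl should be removed far more readily than a tertiary C–H whose enolate would be an exocyclic double bond on a four-membered ring flanked by two substituted carbons. Deprotonation α to the ester is reversible under these equilibrating conditions and unproductive, since that enolate could only close a four-membered ring, whereas each closure is made irreversible by deprotonation of the triketone formed, which also keeps the cyclobutyl ketone masked until the acid quench.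

Step 5
Reactants: 9 [(1α,2α,3β,4β)-2,4-diphenylcyclobutane-1,3-diyl]bis[(2-hydroxy-4-oxocyclohex-1-en-1-yl)methanone]
Product: 10 [(1α,2α,3β,4β)-2,4-diphenylcyclobutane-1,3-diyl]bis[(2,4-dihydroxyphenyl)methanone]
Conditions: I2 (0.4 equiv), DMSO, 80 °C; aq. Na2S2O3
Reagents that add atoms: none
Why: Iodine-catalysed dehydrogenative aromatisation with DMSO as terminal oxidant: the enolised triketone is iodinated α to a ring carbonyl, loses HI and tautomerises to the resorcinol, while DMSO reoxidises HI to iodine; the exocyclic ketone is enolised into the ring and not toward the hindered cyclobutane methine, so C1 and C3 should be left alone.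

## Compound list

1 | α-truxillic acid, (1α,2α,3β,4β)-2,4-diphenylcyclobutane-1,3-dicarboxylic acid | OC(=O)[C@H]1[C@H](c2ccccc2)[C@H](C(=O)O)[C@H]1c1ccccc1 | starting material
2 | (1α,2α,3β,4β)-2,4-diphenylcyclobutane-1,3-dicarbonyl dichloride | O=C(Cl)[C@H]1[C@H](c2ccccc2)[C@H](C(=O)Cl)[C@H]1c1ccccc1 | intermediate
3 | tert-butyl acetoacetate (tert-butyl 3-oxobutanoate) | CC(=O)CC(=O)OC(C)(C)C | starting material
4 | di-tert-butyl 2,2'-[(1α,2α,3β,4β)-2,4-diphenylcyclobutane-1,3-dicarbonyl]bis(3-oxobutanoate) | CC(=O)C(C(=O)OC(C)(C)C)C(=O)[C@H]1[C@H](c2ccccc2)[C@H](C(=O)C(C(C)=O)C(=O)OC(C)(C)C)[C@H]1c1ccccc1 | intermediate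
5 | 2,2'-[(1α,2α,3β,4β)-2,4-diphenylcyclobutane-1,3-dicarbonyl]bis(3-oxobutanoic acid) | CC(=O)C(C(=O)O)C(=O)[C@H]1[C@H](c2ccccc2)[C@H](C(=O)C(C(C)=O)C(=O)O)[C@H]1c1ccccc1 | intermediate (not isolated)
6 | 1,1'-[(1α,2α,3β,4β)-2,4-diphenylcyclobutane-1,3-diyl]bis(butane-1,3-dione) | CC(=O)CC(=O)[C@H]1[C@H](c2ccccc2)[C@H](C(=O)CC(C)=O)[C@H]1c1ccccc1 | intermediate
7 | methyl acrylate | C=CC(=O)OC | starting material
8 | dimethyl 4,4'-[(1α,2α,3β,4β)-2,4-diphenylcyclobutane-1,3-dicarbonyl]bis(5-oxohexanoate) | COC(=O)CCC(C(C)=O)C(=O)[C@H]1[C@H](c2ccccc2)[C@H](C(=O)C(CCC(=O)OC)C(C)=O)[C@H]1c1ccccc1 | intermediate (not isolated)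
9 | [(1α,2α,3β,4β)-2,4-diphenylcyclobutane-1,3-diyl]bis[(2-hydroxy-4-oxocyclohex-1-en-1-yl)methanone], enol form of the bis(4-acylcyclohexane-1,3-dione) | O=C(C1=C(O)CC(=O)CC1)[C@H]1[C@H](c2ccccc2)[C@H](C(=O)C2=C(O)CC(=O)CC2)[C@H]1c1ccccc1 | intermediate
10 | [(1α,2α,3β,4β)-2,4-diphenylcyclobutane-1,3-diyl]bis[(2,4-dihydroxyphenyl)methanone] | O=C(c1ccc(O)cc1O)[C@H]1[C@H](c2ccccc2)[C@H](C(=O)c2ccc(O)cc2O)[C@H]1c1ccccc1 | target

## Step count and risks

Total step count: 5. Longest linear sequence: 5 steps (1 → 2 → 4 → 6 → 9 → 10).

**Step 4 (key step).** Three processes are most likely to go wrong:
- over-addition of acrylate at the central carbon of an arm;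
- stalling of the ring closure, because the second deprotonation is partitioned toward the ester α-position or because tert-butoxide slowly exchanges the methyl ester for a poorer leaving group;
- loss of configuration at C1/C3, or strain-driven ring opening, by enolisation of the cyclobutyl ketone whenever an arm is not held as its diketonate.

The fallback gives up building the arenes and brings them in intact. It sets out from 2. N,O-dimethylhydroxylamine hydrochloride and pyridine in CH2Cl2 should give (1α,2α,3β,4β)-N1,N3-dimethoxy-N1,N3-dimethyl-2,4-diphenylcyclobutane-1,3-dicarboxamide F1. Addition of 2,4-dimethoxyphenylmagnesium bromide in THF at 0 °C, stopped at the ketone by the chelated tetrahedral intermediate, should give [(1α,2α,3β,4β)-2,4-diphenylcyclobutane-1,3-diyl]bis[(2,4-dimethoxyphenyl)methanone] F2. BBr3 in CH2Cl2 should then cleave the four methyl ethers, and the sequence comes back to the route at 10.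

**Step 5.** The dehydrogenation may stop after one ring, the resorcinol rings may be iodinated once they have formed, and the HI present at 80 °C may promote enolisation at C1/C3. The fallback oxidises a protected form. It sets out from 9. Trimethyl orthoformate in methanol with catalytic TsOH should etherify the C4' oxygen, the C2' oxygen being tied up in the hydrogen-bonded β-diketone, to give 6,6'-[(1α,2α,3β,4β)-2,4-diphenylcyclobutane-1,3-dicarbonyl]bis(3-methoxycyclohex-2-en-1-one) F3. DDQ in dioxane should dehydrogenate this vinylogous ester to [(1α,2α,3β,4β)-2,4-diphenylcyclobutane-1,3-diyl]bis[(2-hydroxy-4-methoxyphenyl)methanone] F4. BBr3 in CH2Cl2 should remove the two methyl ethers, coming back at 10.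

**Step 2.** The α-branched acyl chloride may lose configuration at C1/C3 through ketene formation in the presence of the amine, and the twofold acylation at two hindered carbonyl groups may stay incomplete. The fallback replaces acylation and decarboxylation by a direct crossed Claisen reaction. It sets out from 2. Excess 1H-benzotriazole in CH2Cl2 should give [(1α,2α,3β,4β)-2,4-diphenylcyclobutane-1,3-diyl]bis[(1H-benzotriazol-1-yl)methanone] F5. The lithium enolate of acetone (acetone added to lithium diisopropylamide, LiN(iPr)2, THF, −78 °C, at least two equivalents per acyl group because the diketone formed consumes one) should acylate at carbon. This comes back to the route at 6, so steps 2 and 3 are bypassed.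

## Further compounds

F1 | step 4 | (1α,2α,3β,4β)-N1,N3-dimethoxy-N1,N3-dimethyl-2,4-diphenylcyclobutane-1,3-dicarboxamide | CON(C)C(=O)[C@H]1[C@H](c2ccccc2)[C@H](C(=O)N(C)OC)[C@H]1c1ccccc1
F2 | step 4 | [(1α,2α,3β,4β)-2,4-diphenylcyclobutane-1,3-diyl]bis[(2,4-dimethoxyphenyl)methanone] | COc1ccc(C(=O)[C@H]2[C@H](c3ccccc3)[C@H](C(=O)c3ccc(OC)cc3OC)[C@H]2c2ccccc2)c(OC)c1
F3 | step 5 | 6,6'-[(1α,2α,3β,4β)-2,4-diphenylcyclobutane-1,3-dicarbonyl]bis(3-methoxycyclohex-2-en-1-one) | COC1=CC(=O)C(CC1)C(=O)[C@H]1[C@H](c2ccccc2)[C@H](C(=O)C2CCC(OC)=CC2=O)[C@H]1c1ccccc1
F4 | step 5 | [(1α,2α,3β,4β)-2,4-diphenylcyclobutane-1,3-diyl]bis[(2-hydroxy-4-methoxyphenyl)methanone] | COc1ccc(C(=O)[C@H]2[C@H](c3ccccc3)[C@H](C(=O)c3ccc(OC)cc3O)[C@H]2c2ccccc2)c(O)c1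
F5 | step 2 | [(1α,2α,3β,4β)-2,4-diphenylcyclobutane-1,3-diyl]bis[(1H-benzotriazol-1-yl)methanone] | O=C([C@H]1[C@H](c2ccccc2)[C@H](C(=O)n2nnc3ccccc32)[C@H]1c1ccccc1)n1nnc2ccccc21
A1 | alternative 1 | cis,trans,cis-cyclobutane-1,2,3,4-tetracarboxylic 1,2:3,4-dianhydride | O=C1OC(=O)[C@H]2[C@@H]1[C@@H]1C(=O)OC(=O)[C@H]21
A2 | alternative 1 | 1,3-dimethoxybenzene | COc1cccc(OC)c1
A3 | alternative 1 | 2,4-bis(2,4-dimethoxybenzoyl)cyclobutane-1,3-dicarboxylic acid (cis,trans,cis) | O=C(c1ccc(OC)cc1OC)[C@H]1[C@H](C(=O)O)[C@H](C(=O)c2ccc(OC)cc2OC)[C@H]1C(=O)O
A4 | alternative 2 | coumarin | O=C1C=Cc2ccccc2O1
A5 | alternative 2 | anti head-to-tail coumarin photodimer (bis-lactone) | O=C1Oc2ccccc2[C@H]3[C@@H]1[C@@H]1c2ccccc2OC(=O)[C@@H]13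
A6 | alternative 3 | trans-N1,N3-di(quinolin-8-yl)cyclobutane-1,3-dicarboxamide | O=C(Nc1cccc2cccnc12)[C@H]1C[C@H](C(=O)Nc2cccc3cccnc23)C1
A7 | alternative 3 | iodobenzene | Ic1ccccc1
A8 | alternative 3 | 2,4-diphenyl-N,N'-di(quinolin-8-yl)cyclobutane-1,3-dicarboxamide (amides trans, phenyls trans, each phenyl cis to one amide) | O=C(Nc1cccc2cccnc12)[C@H]1[C@H](c2ccccc2)[C@H](C(=O)Nc2cccc3cccnc23)[C@H]1c1ccccc1
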